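**Retrosynthetic overview**
- Feature: carbons C7–C12. The cyclopentenone ring C8–C12 has the C12 carbinol sitting between the C10=C11–C9(=O) enone and C8, and C8 carries exocyclic C7. Together these six carbons are the ring of a 4-alkyl p-quinol from which one ring CH (C7) has been pushed out.
- Key disconnection: C8–C9. It is made by a six-to-five 1,2-acyl shift in the syn-epoxy p-quinol acetate. This gives the 5-(hydroxymethylene)cyclopentenone with C7 at the aldehyde level.
- After it: C6–C7 comes from Suzuki coupling of the E-enol triflate with an E-alkenylboronate. C10–Br is installed last, through the 10,11-epoxide and HBr, because electrophilic bromine would attack C14=C15 first.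
- Before it: a Z-selective Wittig reaction (C14=C15) gives the phenol. Dearomatisation gives the achiral p-quinol, desymmetrising syn-epoxidation of one enone arm fixes C12, and the alcohol is then acetylated.
- Ring order: purchased benzene ring, cyclohexadienone, oxirane-fused cyclohexenone, cyclopentenone. A transient oxirane on C10–C11 appears at the end.

Key step: step 6

Assumption: prostanoid numbering (C1 ester carbon to C20) is used throughout, and the sense of induction in step 4 is to be established in a test run that shows which arm is attacked.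

**Step 1**
Reactants: 1 4-(2-bromoethyl)phenol
Product: 2 [2-(4-hydroxyphenyl)ethyl]triphenylphosphonium bromide
Conditions: PPh3, MeCN, reflux
Reagents that add atoms: triphenylphosphine, c1ccc(cc1)P(c1ccccc1)c1ccccc1
Why: SN2 displacement of the primary bromide by the phosphine (phosphonium salt formation) proceeds under neutral conditions, in which the free phenol is a spectator.

**Step 2**
Reactants: 2 [2-(4-hydroxyphenyl)ethyl]triphenylphosphonium bromide; 3 hexanal
Product: 5 4-[(Z)-oct-2-enyl]phenol, via sodium ylide phenolate 4 (not isolated)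
Conditions: NaN(SiMe3)2 (2.1 equiv), THF, 0 °C; then 3, −78 °C to rt; aq NH4Cl
Reagents that add atoms: none
Why: In this salt-free Wittig olefination the first equivalent of base is spent on the phenol (as in the carboxyalkylphosphonium protocol), and the non-stabilised ylide adds to the aliphatic aldehyde under kinetic control through the cis-oxaphosphetane, which sets C14=C15 as Z.

**Step 3**
Reactants: 5 4-[(Z)-oct-2-enyl]phenol
Product: 6 4-hydroxy-4-[(Z)-oct-2-enyl]cyclohexa-2,5-dienone
Conditions: PhI(OAc)2, MeCN/H2O, 0 °C
Reagents that add atoms: water, O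
Why: In this oxidative dearomatisation of a 4-alkylphenol, ligand exchange at iodine activates the ring and water attacks the para carbon to give the achiral p-quinol, while the isolated alkene is not oxidised by this reagent.

**Step 4**
Reactants: 6 4-hydroxy-4-[(Z)-oct-2-enyl]cyclohexa-2,5-dienone
Product: 7 (4R,5S,6R)-5,6-epoxy-4-hydroxy-4-[(Z)-oct-2-enyl]cyclohex-2-enone (epoxide syn to OH)
Conditions: 9-amino-9-deoxy-epi-quinidine or 9-amino-9-deoxy-epi-quinine as the bis(trifluoroacetate) (10 mol %, the pseudo-enantiomer that gives (4R,5S,6R)-7), 50% aq H2O2 (1.2 equiv), dioxane, 30 °C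
Reagents that add atoms: hydrogen peroxide, OO
Why: Proposed new method: the primary-amine salt should condense with the dienone carbonyl to a chiral iminium ion, H2O2 held by the protonated quinuclidine adds to one π-face of a β-carbon, and the β-peroxy enamine closes to the cis-epoxide (amine-catalysed Weitz–Scheffer epoxidation); because peroxide nucleophiles attack 4-alkyl-4-hydroxydienones on the hydroxyl-bearing face (hydrogen bond to H2O2, smaller substituent), the face preference of the catalyst becomes a choice between the two enantiotopic enone arms and sets C12 together with both oxirane carbons, a mismatched attack gives a separable anti diastereomer rather than the enantiomer, and the minor enantiomer keeps the catalyst-matched arm and is drained by a faster second epoxidation; the closest known reaction type is the amine-salt-catalysed asymmetric H2O2 epoxidation of simple cyclohex-2-enones, which has not been shown on cross-conjugated p-quinols.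

**Step 5**
Reactants: 7 (4R,5S,6R)-5,6-epoxy-4-hydroxy-4-[(Z)-oct-2-enyl]cyclohex-2-enone
Product: 8 (4R,5S,6R)-4-acetoxy-5,6-epoxy-4-[(Z)-oct-2-enyl]cyclohex-2-enone (epoxide syn to OAc)
Conditions: Ac2O, Et3N, 4-(dimethylamino)pyridine (cat.), CH2Cl2, 0 °C to rt
Reagents that add atoms: acetic anhydride, CC(=O)OC(C)=O
Why: Nucleophile-catalysed acylation of the tertiary alcohol touches no stereocentre, the amine bases leave the epoxy enone intact, and the ester removes the strong oxygen donor that would drive a semipinacol shift from C12.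

**Step 6**
Reactants: 8 (4R,5S,6R)-4-acetoxy-5,6-epoxy-4-[(Z)-oct-2-enyl]cyclohex-2-enone
Product: 10 (4R,5Z)-4-acetoxy-5-(hydroxymethylene)-4-[(Z)-oct-2-enyl]cyclopent-2-enone, via 5-formyl ketone 9 (not isolated)
Conditions: BF3·OEt2 (25 mol %), CH2Cl2, −40 to 0 °C; pH 7 buffer
Reagents that add atoms: none
Why: Proposed new method: BF3 binds the epoxide oxygen and, as the C8–O bond (the carbon next to C12) stretches, the C9 acyl carbon slides from C7 to C8 at the rear of the breaking bond while C7–O becomes the formyl C=O, so no free cation has to develop beside the acetate. The closest known reaction type is the BF3-induced 1,2-acyl shift of cyclic α,β-epoxy ketones to ring-contracted 2-formyl ketones, known for β-alkylated cyclohexenone oxides but not for an epoxy p-quinol ester with a secondary, acyloxy-flanked β-carbon. The cyclopentenone ring C8–C12 closes not by cyclisation but by this suprafacial 1,2-shift inside the six-membered ring (six to five), which forms C8–C9 and leaves C7 exocyclic. The only new stereocentre, C8 in 9, is set by inversion at the migration terminus (formyl cis to acetate) and disappears on enolisation to the hydrogen-bonded Z-enol 10, whereas C12 is a spectator and keeps its configuration. The acyl shift must beat hydride shift from C7, migration of C11 or C13 from C12, and acetoxonium formation: collapse of the C7 alkoxide to a carbonyl favours groups leaving C7, acyl outruns hydrogen in this rearrangement type, the acetyl group makes the C12 oxygen a poor donor, and the acetate sits syn to the epoxide oxygen and cannot reach the rear of C8. Loss of acetic acid from 10 is held back because it would create a cyclopentadienone.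

**Step 7**
Reactants: 10 (4R,5Z)-4-acetoxy-5-(hydroxymethylene)-4-[(Z)-oct-2-enyl]cyclopent-2-enone
Product: 11 (4R,5E)-4-acetoxy-4-[(Z)-oct-2-enyl]-5-[(trifluoromethylsulfonyloxy)methylene]cyclopent-2-enone
Conditions: Tf2O, i-Pr2NEt, CH2Cl2, −78 °C
Reagents that add atoms: trifluoromethanesulfonic anhydride, O=S(=O)(OS(=O)(=O)C(F)(F)F)C(F)(F)F
Why: In this enol triflation of a 1,3-dicarbonyl compound under non-chelating conditions, the ammonium enolate relaxes from the chelate-like U shape to the dipole-minimised form with O7 anti to C9=O, so sulfonylation of the aldehyde-derived oxygen should give the E-triflate that defines C7=C8.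

**Step 8**
Reactants: 12 methyl hex-5-ynoate
Product: 13 methyl (E)-6-(4,4,5,5-tetramethyl-1,3,2-dioxaborolan-2-yl)hex-5-enoate
Conditions: pinacolborane, Cp2Zr(H)Cl (10 mol %), Et3N (10 mol %), neat, 60 °C
Reagents that add atoms: pinacolborane, [H]B1OC(C)(C)C(C)(C)O1
Why: Zirconocene-hydride-catalysed hydroboration of the terminal alkyne is a syn addition with boron at the terminal carbon, which sets C5=C6 as E and tolerates the ester.

**Step 9**
Reactants: 11 (4R,5E)-enol triflate; 13 methyl (E)-6-(pinacolboryl)hex-5-enoate
Product: 14 methyl (5E,7E,12R,14Z)-12-acetoxy-9-oxoprosta-5,7,10,14-tetraenoate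
Conditions: Pd(PPh3)4 (5 mol %), K3PO4, THF/H2O, rt
Reagents that add atoms: none
Why: In this Suzuki–Miyaura coupling zerovalent palladium inserts rapidly into the electron-poor vinylogous acyl triflate, both alkenyl partners couple with retention to give the 5E,7E-diene, and phosphate base at room temperature spares the acetate and the ester.

**Step 10**
Reactants: 14 methyl (5E,7E,12R,14Z)-12-acetoxy-9-oxoprosta-5,7,10,14-tetraenoate
Product: 15 methyl (5E,7E,10S,11R,12S,14Z)-12-acetoxy-10,11-epoxy-9-oxoprosta-5,7,14-trienoate (oxirane drawn cis to the acetate; either face serves)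
Conditions: 30% aq H2O2, NaOH (cat.), MeOH, −20 °C
Reagents that add atoms: hydrogen peroxide, OO
Why: In this Weitz–Scheffer epoxidation hydroperoxide adds at C11 of the strained endocyclic enone, the most electrophilic β-carbon of a cross-conjugated 5-alkylidenecyclopent-2-enone, while the isolated C14=C15 alkene is inert to a nucleophilic oxidant, and the two new stereocentres are erased in the next step.

**Step 11**
Reactants: 15 methyl (5E,7E,10S,11R,12S,14Z)-12-acetoxy-10,11-epoxy-9-oxoprosta-5,7,14-trienoate
Product: 17 methyl (5E,7E,12R,14Z)-12-acetoxy-10-bromo-9-oxoprosta-5,7,10,14-tetraenoate, via trans-bromohydrin 16 (not isolated)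
Conditions: 48% aq HBr, THF, 0 °C to rt
Reagents that add atoms: hydrogen bromide, Br
Why: In this known conversion of an α,β-epoxy ketone into an α-halo enone, bromide opens the protonated oxirane at C10 (activated by the carbonyl, whereas C11 is shielded by quaternary C12) and the β-hydroxy ketone dehydrates through its enol, so bromine arrives as a nucleophile and C14=C15 is never exposed to electrophilic bromine.

**Compound list**
1 | 4-(2-bromoethyl)phenol | Oc1ccc(CCBr)cc1 | starting material
2 | [2-(4-hydroxyphenyl)ethyl]triphenylphosphonium bromide | [Br-].Oc1ccc(CC[P+](c2ccccc2)(c2ccccc2)c2ccccc2)cc1 | intermediate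
3 | hexanal | CCCCCC=O | starting material
4 | sodium 4-[2-(triphenylphosphoranylidene)ethyl]phenolate | [Na+].[O-]c1ccc(CC=P(c2ccccc2)(c2ccccc2)c2ccccc2)cc1 | intermediate
5 | 4-[(Z)-oct-2-enyl]phenol | CCCCC/C=C\Cc1ccc(O)cc1 | intermediate
6 | 4-hydroxy-4-[(Z)-oct-2-enyl]cyclohexa-2,5-dienone | CCCCC/C=C\CC1(O)C=CC(=O)C=C1 | intermediate
7 | (4R,5S,6R)-5,6-epoxy-4-hydroxy-4-[(Z)-oct-2-enyl]cyclohex-2-enone | CCCCC/C=C\C[C@@]1(O)C=CC(=O)[C@@H]2O[C@H]12 | intermediate
8 | (4R,5S,6R)-4-acetoxy-5,6-epoxy-4-[(Z)-oct-2-enyl]cyclohex-2-enone | CCCCC/C=C\C[C@@]1(OC(C)=O)C=CC(=O)[C@@H]2O[C@H]12 | intermediate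
9 | (4R,5S)-4-acetoxy-5-formyl-4-[(Z)-oct-2-enyl]cyclopent-2-enone | CCCCC/C=C\C[C@@]1(OC(C)=O)C=CC(=O)[C@@H]1C=O | intermediate
10 | (4R,5Z)-4-acetoxy-5-(hydroxymethylene)-4-[(Z)-oct-2-enyl]cyclopent-2-enone | CCCCC/C=C\C[C@@]1(OC(C)=O)C=CC(=O)/C1=C\O | intermediate
11 | (4R,5E)-4-acetoxy-4-[(Z)-oct-2-enyl]-5-[(trifluoromethylsulfonyloxy)methylene]cyclopent-2-enone | CCCCC/C=C\C[C@@]1(OC(C)=O)C=CC(=O)/C1=C/OS(=O)(=O)C(F)(F)F | intermediate
12 | methyl hex-5-ynoate | C#CCCCC(=O)OC | starting material
13 | methyl (E)-6-(4,4,5,5-tetramethyl-1,3,2-dioxaborolan-2-yl)hex-5-enoate | COC(=O)CCC/C=C/B1OC(C)(C)C(C)(C)O1 | intermediate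
14 | methyl (5E,7E,12R,14Z)-12-acetoxy-9-oxoprosta-5,7,10,14-tetraenoate | CCCCC/C=C\C[C@@]1(OC(C)=O)C=CC(=O)/C1=C/C=C/CCCC(=O)OC | intermediate
15 | methyl (5E,7E,10S,11R,12S,14Z)-12-acetoxy-10,11-epoxy-9-oxoprosta-5,7,14-trienoate | CCCCC/C=C\C[C@@]1(OC(C)=O)[C@@H]2O[C@@H]2C(=O)/C1=C/C=C/CCCC(=O)OC | intermediate
16 | methyl (5E,7E,10R,11S,12S,14Z)-12-acetoxy-10-bromo-11-hydroxy-9-oxoprosta-5,7,14-trienoate | CCCCC/C=C\C[C@@]1(OC(C)=O)[C@H](O)[C@@H](Br)C(=O)/C1=C/C=C/CCCC(=O)OC | intermediate
17 | methyl (5E,7E,12R,14Z)-12-acetoxy-10-bromo-9-oxoprosta-5,7,10,14-tetraenoate | CCCCC/C=C\C[C@@]1(OC(C)=O)C=C(Br)C(=O)/C1=C/C=C/CCCC(=O)OC | target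

**Step count**
- Total steps: 11.
- Longest linear sequence: 10 (steps 1–7 and 9–11). Step 8 is the side branch.

**Steps most likely to fail**

Step 6.
- Risk: the oxirane may stay closed because the acetate withdraws electron density from C8. It may also open with hydride shift, or with migration of the octenyl group followed by aromatisation.
- Fallback (known chemistry only, no ring contraction): chirality transfer on a purchased cyclopentenone, then aldol condensation. It sets out from methyl hex-5-ynoate 12 and comes back to the route at 14.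
- Semihydrogenation of 12 (H2, Pd/CaCO3–Pb(OAc)2, quinoline) gives methyl hex-5-enoate F1. Cross-metathesis with crotonaldehyde (second-generation Hoveyda–Grubbs catalyst) gives methyl (E)-7-oxohept-5-enoate F2.
- Commercial (Z)-oct-2-en-1-ol is converted (MsCl, LiCl, 2,4,6-collidine, DMF) into (Z)-1-chlorooct-2-ene F3. With activated barium (BaI2, lithium biphenylide, THF, −78 °C) this gives (Z)-oct-2-enylbarium chloride F4.
- This reagent type adds to carbonyl groups through its α-carbon with retention of the Z geometry. With commercial (R)-4-(tert-butyldimethylsilyloxy)cyclopent-2-enone it should add 1,2 and anti to the silyloxy group, giving (1S,4R)-4-(tert-butyldimethylsilyloxy)-1-[(Z)-oct-2-enyl]cyclopent-2-en-1-ol F5. The other diastereomer is removed by chromatography.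
- Bu4NF gives (1S,4R)-1-[(Z)-oct-2-enyl]cyclopent-2-ene-1,4-diol F6. MnO2 oxidises only the secondary allylic alcohol, giving (S)-4-hydroxy-4-[(Z)-oct-2-enyl]cyclopent-2-enone F7, in which the silyloxy stereocentre has been traded for C12.
- Double deprotonation (LiN(i-Pr)2, 2.2 equiv, THF, −78 °C) and aldol addition of C8 to F2 gives methyl (5E,14Z)-7,12-dihydroxy-9-oxoprosta-5,10,14-trienoate F8.
- Ac2O, 4-(dimethylamino)pyridine and pyridine give methyl (5E,14Z)-7,12-diacetoxy-9-oxoprosta-5,10,14-trienoate F9, which loses the C7 acetate by E1cB elimination to give 14.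

Step 4.
- Risk: iminium formation from the cross-conjugated, γ-quaternary dienone may be too slow. The catalyst may discriminate poorly between the two arms, or the second arm may be epoxidised as well.
- Fallback (known chemistry): racemic directed epoxidation, then resolution. It sets out from 6 and comes back at 7.
- t-BuOOH with catalytic benzyltrimethylammonium hydroxide in THF at 0 °C epoxidises p-quinols on the hydroxyl face. It gives the racemic syn-epoxide, that is 7 together with its mirror image (4S,5R,6S)-5,6-epoxy-4-hydroxy-4-[(Z)-oct-2-enyl]cyclohex-2-enone F10.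
- The enantiomers are separated by preparative chromatography on a cellulose- or amylose-carbamate chiral phase, and only 7 is carried on.

Step 7.
- Risk: sulfonylation may follow the chelated enol geometry and give the Z-triflate or a mixture. The crowded E-isomer may isomerise, or the enolate may lose acetate.
- Fallback: the geometry is corrected after the coupling instead of before it. It sets out from 10 and comes back at 14.
- Under chelating conditions (NaH, then PhNTf2, THF, 0 °C) 10 is converted deliberately into (4R,5Z)-4-acetoxy-4-[(Z)-oct-2-enyl]-5-[(trifluoromethylsulfonyloxy)methylene]cyclopent-2-enone F11.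
- Suzuki coupling with 13 under the conditions of step 9 gives, with retention, methyl (5E,7Z,12R,14Z)-12-acetoxy-9-oxoprosta-5,7,10,14-tetraenoate F12.
- A trace of I2 in daylight (reversible iodine-atom addition to the conjugated dienone) equilibrates C7=C8 towards the 7E isomer 14. Remaining 7Z material is separated and resubmitted.

**Further compounds**
F1 | step 6 | methyl hex-5-enoate | C=CCCCC(=O)OC
F2 | step 6 | methyl (E)-7-oxohept-5-enoate | O=C/C=C/CCCC(=O)OC
F3 | step 6 | (Z)-1-chlorooct-2-ene | CCCCC/C=C\CCl
F4 | step 6 | (Z)-oct-2-enylbarium chloride | CCCCC/C=C\C[Ba]Cl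
F5 | step 6 | (1S,4R)-4-(tert-butyldimethylsilyloxy)-1-[(Z)-oct-2-enyl]cyclopent-2-en-1-ol | CCCCC/C=C\C[C@@]1(O)C=C[C@H](O[Si](C)(C)C(C)(C)C)C1
F6 | step 6 | (1S,4R)-1-[(Z)-oct-2-enyl]cyclopent-2-ene-1,4-diol | CCCCC/C=C\C[C@@]1(O)C=C[C@H](O)C1
F7 | step 6 | (S)-4-hydroxy-4-[(Z)-oct-2-enyl]cyclopent-2-enone | CCCCC/C=C\C[C@@]1(O)C=CC(=O)C1
F8 | step 6 | methyl (5E,14Z)-7,12-dihydroxy-9-oxoprosta-5,10,14-trienoate (12R, mixture at C7 and C8) | CCCCC/C=C\C[C@@]1(O)C=CC(=O)C1C(O)/C=C/CCCC(=O)OC
F9 | step 6 | methyl (5E,14Z)-7,12-diacetoxy-9-oxoprosta-5,10,14-trienoate (12R, mixture at C7 and C8) | CCCCC/C=C\C[C@@]1(OC(C)=O)C=CC(=O)C1C(OC(C)=O)/C=C/CCCC(=O)OC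
F10 | step 4 | (4S,5R,6S)-5,6-epoxy-4-hydroxy-4-[(Z)-oct-2-enyl]cyclohex-2-enone | CCCCC/C=C\C[C@]1(O)C=CC(=O)[C@H]2O[C@@H]12
F11 | step 7 | (4R,5Z)-4-acetoxy-4-[(Z)-oct-2-enyl]-5-[(trifluoromethylsulfonyloxy)methylene]cyclopent-2-enone | CCCCC/C=C\C[C@@]1(OC(C)=O)C=CC(=O)/C1=C\OS(=O)(=O)C(F)(F)F
F12 | step 7 | methyl (5E,7Z,12R,14Z)-12-acetoxy-9-oxoprosta-5,7,10,14-tetraenoate | CCCCC/C=C\C[C@@]1(OC(C)=O)C=CC(=O)/C1=C\C=C\CCCC(=O)OC
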